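**Retrosynthetic overview** (drimane numbering C1–C12; ring A = C1–C5/C10, ring B = C5–C10)

1. Ring A is bought intact as enone 1. Ring B is the only ring built and is closed last, at C8–C9.
2. C11 aldehyde ⇐ CH2NO2 (Nef). Carrying C11 as a nitro carbon turns C9, an aldehyde α-carbon in the target, into an electrophile.
3. C8–C9 (key bond): the α-carbon of the C12 enal, as its dienamine, adds to the nitroalkene carbon C9. Two aldehyde α-carbons are joined (Rauhut–Currier type), giving the C7=C8 enal and the C9 centre in one step.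
4. C9–C10: ketone enolate + nitroenamine (addition–elimination) anti to the C5 chain, which fixes the trans ring fusion before ring B exists. C5–C6: asymmetric 1,2-allylation of the enone, then anionic oxy-Cope transfer of the allyl group from C1 to C5.
5. C1–O: CBS reduction and acylation. The enal arm comes from cross-metathesis of the allyl group with crotonaldehyde.

Assumption: every compound marked "starting material" in the list is bought as such; the BINOL antipode in step 1 is the one that gives the 1R alcohol.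

**Step 1**
Reactants: 1 2,4,4-trimethylcyclohex-2-en-1-one; 2 tetraallylstannane Sn(CH2CH=CH2)4
Product: 3 (1R)-2,4,4-trimethyl-1-(prop-2-en-1-yl)cyclohex-2-en-1-ol
Conditions: Ti(OiPr)4 (30 mol %), (R)-BINOL (30 mol %), iPrOH (20 equiv), 2 (1.5 equiv), CH2Cl2, rt
Reagents that add atoms: tetraallylstannane, C=CC[Sn](CC=C)(CC=C)CC=C
Why: Catalytic asymmetric ketone allylation (Walsh titanium–BINOLate method, which works best on α-substituted cyclic enones and adds 1,2 only) delivers the allyl group to one face of the carbonyl and sets the C1 carbinol centre (R), whose chirality is relayed to C5 in step 2.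

**Step 2**
Reactants: 3 (1R)-2,4,4-trimethyl-1-(prop-2-en-1-yl)cyclohex-2-en-1-ol; 4 (E)-N,N-dimethyl-2-nitroethen-1-amine
Product: 6 (2S,3S)-2,4,4-trimethyl-2-[(E)-2-nitroethenyl]-3-(prop-2-en-1-yl)cyclohexan-1-one, via potassium enolate 5 (not isolated)
Conditions: KH (1.2 equiv), 18-crown-6 (1.2 equiv), THF, 0 → 40 °C; then 4 (1.3 equiv), −78 → 0 °C; then 1 M HCl
Reagents that add atoms: (E)-N,N-dimethyl-2-nitroethen-1-amine, CN(C)/C=C/[N+](=O)[O-]
Why: Anionic oxy-Cope rearrangement ([3,3], suprafacial across the ring, so the allyl group leaves C1 and arrives on the same face of C5 with 1,3-chirality transfer) gives the regiodefined enolate 5, which undergoes Severin–Fuji nitroolefination (addition to the push–pull nitroenamine, loss of dimethylamine on acidification) anti to the neighbouring allyl group, setting quaternary C10 with the nitrovinyl group trans to the C5 chain.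

**Step 3**
Reactants: 6 (2S,3S)-2,4,4-trimethyl-2-[(E)-2-nitroethenyl]-3-(prop-2-en-1-yl)cyclohexan-1-one
Product: 7 (1R,2S,3S)-2,4,4-trimethyl-2-[(E)-2-nitroethenyl]-3-(prop-2-en-1-yl)cyclohexan-1-ol
Conditions: (S)-2-methyl-CBS-oxazaborolidine (20 mol %), catecholborane (2 equiv), toluene, −78 → −30 °C; then MeOH, pH 7 buffer
Reagents that add atoms: none
Why: Corey–Bakshi–Shibata reduction: catecholborane should neither hydroborate the allyl group nor reduce the nitroalkene at low temperature (my expectation, not a documented case), and the (S)-catalyst (large side = quaternary C10, small side = C2) delivers hydride to the face also favoured by axial attack, giving the equatorial 1β (1R) alcohol.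

**Step 4**
Reactants: 7 (1R,2S,3S)-2,4,4-trimethyl-2-[(E)-2-nitroethenyl]-3-(prop-2-en-1-yl)cyclohexan-1-ol; 8 (2E)-3-(4-methoxyphenyl)prop-2-enoyl chloride
Product: 9 (1R,2S,3S)-2,4,4-trimethyl-2-[(E)-2-nitroethenyl]-3-(prop-2-en-1-yl)cyclohexyl (2E)-3-(4-methoxyphenyl)prop-2-enoate
Conditions: 8 (1.5 equiv), pyridine (3 equiv), DMAP (10 mol %), CH2Cl2, 0 °C → rt
Reagents that add atoms: (2E)-3-(4-methoxyphenyl)prop-2-enoyl chloride, COc1ccc(/C=C/C(Cl)=O)cc1
Why: DMAP-catalysed acylation (nucleophilic catalysis) of the secondary alcohol touches no stereocentre, and the nitroalkene, which has no γ-hydrogen and is shielded by the quaternary carbon, tolerates the mild base.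

**Step 5**
Reactants: 9 (1R,2S,3S)-2,4,4-trimethyl-2-[(E)-2-nitroethenyl]-3-(prop-2-en-1-yl)cyclohexyl (2E)-3-(4-methoxyphenyl)prop-2-enoate; 10 (2E)-but-2-enal
Product: 11 (1R,2S,3S)-2,4,4-trimethyl-2-[(E)-2-nitroethenyl]-3-[(2E)-4-oxobut-2-en-1-yl]cyclohexyl (2E)-3-(4-methoxyphenyl)prop-2-enoate
Conditions: 10 (5 equiv), second-generation Hoveyda–Grubbs catalyst RuCl2(H2IMes)(=CH-C6H4-2-OiPr) (5 mol %), CH2Cl2, 40 °C
Reagents that add atoms: (2E)-but-2-enal, C/C=C/C=O
Why: Olefin cross-metathesis of the terminal allyl group with excess crotonaldehyde gives the (E)-enal with loss of propene, while the electron-poor 1,2-disubstituted nitroalkene and cinnamate double bonds stay out of the metathesis.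

**Step 6 (key step)**
Reactants: 11 (1R,2S,3S)-2,4,4-trimethyl-2-[(E)-2-nitroethenyl]-3-[(2E)-4-oxobut-2-en-1-yl]cyclohexyl (2E)-3-(4-methoxyphenyl)prop-2-enoate
Product: 13 (1R,4aS,8R,8aS)-7-formyl-4,4,8a-trimethyl-8-(nitromethyl)-1,2,3,4,4a,5,8,8a-octahydronaphthalen-1-yl (2E)-3-(4-methoxyphenyl)prop-2-enoate, via pyrrolidine dienamine 12 (not isolated)
Conditions: pyrrolidine (20 mol %), PhCO2H (20 mol %), toluene, 40 °C
Reagents that add atoms: none
Why: Proposed new method: pyrrolidine condenses only with the aldehyde and γ-deprotonation gives dienamine 12, whose α-carbon C8 adds through a six-membered chair-like transition state to nitroalkene carbon C9 (made electrophilic by the nitro group although it is an aldehyde α-carbon in the target), after which iminium/dienamine proton shifts bring the C7=C8 bond back into conjugation and hydrolysis releases 13; the trans C5/C10 substituents force a trans-fused ring B, and the nitrovinyl group should react through the rotamer in which the C10 methyl eclipses the alkene (least allylic strain), placing CH2NO2 equatorial (9β, 8R in the name); the closest known reaction types are the amine-catalysed intramolecular Rauhut–Currier cyclisation of dienals via dienamines and the α-selective dienamine Michael addition of enals to nitroalkenes.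

**Step 7**
Reactants: 13 (1R,4aS,8R,8aS)-7-formyl-4,4,8a-trimethyl-8-(nitromethyl)-1,2,3,4,4a,5,8,8a-octahydronaphthalen-1-yl (2E)-3-(4-methoxyphenyl)prop-2-enoate
Product: 15 (1R,4aS,8R,8aS)-7,8-diformyl-4,4,8a-trimethyl-1,2,3,4,4a,5,8,8a-octahydronaphthalen-1-yl (2E)-3-(4-methoxyphenyl)prop-2-enoate, via nitronate salt 14 (not isolated)
Conditions: DBU (1.05 equiv), THF, −20 °C; then aq. TiCl3 (4 equiv), NH4OAc buffer (pH 5–6), 0 °C → rt
Reagents that add atoms: water, O
Why: Nef reaction in McMurry's reductive form: nitronate 14 is reduced by aqueous TiCl3 to the imine, which hydrolyses in the weakly acidic buffer to the C11 aldehyde without base strong enough to epimerise C9 or deconjugate the enal, and the cinnamate ester is untouched.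

**Compound list**

1 | 2,4,4-trimethylcyclohex-2-en-1-one | CC1=CC(C)(C)CCC1=O | starting material
2 | tetraallylstannane, Sn(CH2CH=CH2)4 | C=CC[Sn](CC=C)(CC=C)CC=C | starting material
3 | (1R)-2,4,4-trimethyl-1-(prop-2-en-1-yl)cyclohex-2-en-1-ol | C=CC[C@]1(O)CCC(C)(C)C=C1C | intermediate
4 | (E)-N,N-dimethyl-2-nitroethen-1-amine | CN(C)/C=C/[N+](=O)[O-] | starting material
5 | potassium (3S)-2,4,4-trimethyl-3-(prop-2-en-1-yl)cyclohex-1-en-1-olate | C=CC[C@@H]1C(C)=C([O-])CCC1(C)C.[K+] | intermediate
6 | (2S,3S)-2,4,4-trimethyl-2-[(E)-2-nitroethenyl]-3-(prop-2-en-1-yl)cyclohexan-1-one | O=C1CCC(C)(C)[C@H](CC=C)[C@@]1(C)/C=C/[N+](=O)[O-] | intermediate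
7 | (1R,2S,3S)-2,4,4-trimethyl-2-[(E)-2-nitroethenyl]-3-(prop-2-en-1-yl)cyclohexan-1-ol | O[C@@H]1CCC(C)(C)[C@H](CC=C)[C@@]1(C)/C=C/[N+](=O)[O-] | intermediate
8 | (2E)-3-(4-methoxyphenyl)prop-2-enoyl chloride | COc1ccc(/C=C/C(Cl)=O)cc1 | starting material
9 | (1R,2S,3S)-2,4,4-trimethyl-2-[(E)-2-nitroethenyl]-3-(prop-2-en-1-yl)cyclohexyl (2E)-3-(4-methoxyphenyl)prop-2-enoate | COc1ccc(/C=C/C(=O)O[C@@H]2CCC(C)(C)[C@H](CC=C)[C@@]2(C)/C=C/[N+](=O)[O-])cc1 | intermediate
10 | (2E)-but-2-enal | C/C=C/C=O | starting material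
11 | (1R,2S,3S)-2,4,4-trimethyl-2-[(E)-2-nitroethenyl]-3-[(2E)-4-oxobut-2-en-1-yl]cyclohexyl (2E)-3-(4-methoxyphenyl)prop-2-enoate | COc1ccc(/C=C/C(=O)O[C@@H]2CCC(C)(C)[C@H](C/C=C/C=O)[C@@]2(C)/C=C/[N+](=O)[O-])cc1 | intermediate
12 | (1R,2S,3S)-2,4,4-trimethyl-2-[(E)-2-nitroethenyl]-3-[(1Z,3E)-4-(pyrrolidin-1-yl)buta-1,3-dien-1-yl]cyclohexyl (2E)-3-(4-methoxyphenyl)prop-2-enoate | COc1ccc(/C=C/C(=O)O[C@@H]2CCC(C)(C)[C@H](/C=C\C=C\N3CCCC3)[C@@]2(C)/C=C/[N+](=O)[O-])cc1 | intermediate
13 | (1R,4aS,8R,8aS)-7-formyl-4,4,8a-trimethyl-8-(nitromethyl)-1,2,3,4,4a,5,8,8a-octahydronaphthalen-1-yl (2E)-3-(4-methoxyphenyl)prop-2-enoate | COc1ccc(/C=C/C(=O)O[C@@H]2CCC(C)(C)[C@@H]3CC=C(C=O)[C@H](C[N+](=O)[O-])[C@@]23C)cc1 | intermediate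
14 | C11 nitronate of 13 as its protonated-DBU salt (all stereocentres as in 13) | COc1ccc(/C=C/C(=O)O[C@@H]2CCC(C)(C)[C@@H]3CC=C(C=O)[C@H](C=[N+]([O-])[O-])[C@@]23C)cc1.C1CCC2=[NH+]CCCN2CC1 | intermediate
15 | (1R,4aS,8R,8aS)-7,8-diformyl-4,4,8a-trimethyl-1,2,3,4,4a,5,8,8a-octahydronaphthalen-1-yl (2E)-3-(4-methoxyphenyl)prop-2-enoate (1β-(E)-p-methoxycinnamoyloxy-polygodial, CNP0328580.1) | COc1ccc(/C=C/C(=O)O[C@@H]2CCC(C)(C)[C@@H]3CC=C(C=O)[C@H](C=O)[C@@]23C)cc1 | target

**Total step count:** 7. **Longest linear sequence:** 7 steps (1 → 15).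

**Steps most likely to fail**

Step 6 (ring B closure). The neopentyl nitroalkene may react slowly, and the C9 configuration rests on a conformational argument (equatorial CH2NO2 suffers a peri interaction with the C1 ester oxygen), so the 9-epimer may form. The fallback sets out from 11 and comes back at 13. An organocatalytic reductive Michael cyclisation (Hantzsch ester, dibenzylammonium trifluoroacetate, THF) reduces the enal iminium to a saturated enamine, which closes onto the nitroalkene through a chair with both new substituents equatorial. This gives (1R,4aS,7R,8S,8aS)-7-formyl-4,4,8a-trimethyl-8-(nitromethyl)decahydronaphthalen-1-yl (2E)-3-(4-methoxyphenyl)prop-2-enoate F3. IBX dehydrogenation (DMSO, 65 °C) then introduces the C7=C8 double bond from the accessible C7 methylene and gives 13.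

Step 2 (oxy-Cope and nitroolefination). The potassium alkoxide may fragment to enone and allyl anion and recombine, which would erode the enantiomeric purity, and the enolate carbon is very congested. The fallback sets out from 3 and comes back at 5. Silylation (TMSCl, imidazole, DMF) gives (1R)-trimethyl{[2,4,4-trimethyl-1-(prop-2-en-1-yl)cyclohex-2-en-1-yl]oxy}silane F1. A neutral thermal siloxy-Cope rearrangement (decalin, sealed tube or flow, 280 °C) is concerted and cannot fragment; it gives trimethyl{[(3S)-2,4,4-trimethyl-3-(prop-2-en-1-yl)cyclohex-1-en-1-yl]oxy}silane F2, which can be purified. KOt-Bu in THF then cleaves the O–Si bond and regenerates enolate 5, which is treated with 4 as in step 2.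

Step 7 (Nef). The nitronate may add to the enal of a second molecule, and the product dialdehyde epimerises at C9 and deconjugates easily. The fallback sets out from 13 and comes back at 15. Reduction with SnCl2·2H2O, PhSH and Et3N in MeCN (thiophenol adds to the hindered enal only reversibly) takes the primary nitro group to (1R,4aS,8R,8aS)-7-formyl-8-[(E)-(hydroxyimino)methyl]-4,4,8a-trimethyl-1,2,3,4,4a,5,8,8a-octahydronaphthalen-1-yl (2E)-3-(4-methoxyphenyl)prop-2-enoate F4. Acidic transoximation with aqueous glyoxylic acid in THF at rt then frees the C11 aldehyde 15 with no base present.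

**Further compounds**

F1 | step 2 | (1R)-trimethyl{[2,4,4-trimethyl-1-(prop-2-en-1-yl)cyclohex-2-en-1-yl]oxy}silane | C=CC[C@]1(O[Si](C)(C)C)CCC(C)(C)C=C1C
F2 | step 2 | trimethyl{[(3S)-2,4,4-trimethyl-3-(prop-2-en-1-yl)cyclohex-1-en-1-yl]oxy}silane | C=CC[C@@H]1C(C)=C(O[Si](C)(C)C)CCC1(C)C
F3 | step 6 | (1R,4aS,7R,8S,8aS)-7-formyl-4,4,8a-trimethyl-8-(nitromethyl)decahydronaphthalen-1-yl (2E)-3-(4-methoxyphenyl)prop-2-enoate | COc1ccc(/C=C/C(=O)O[C@@H]2CCC(C)(C)[C@@H]3CC[C@@H](C=O)[C@H](C[N+](=O)[O-])[C@@]23C)cc1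
F4 | step 7 | (1R,4aS,8R,8aS)-7-formyl-8-[(E)-(hydroxyimino)methyl]-4,4,8a-trimethyl-1,2,3,4,4a,5,8,8a-octahydronaphthalen-1-yl (2E)-3-(4-methoxyphenyl)prop-2-enoate | COc1ccc(/C=C/C(=O)O[C@@H]2CCC(C)(C)[C@@H]3CC=C(C=O)[C@H](/C=N/O)[C@@]23C)cc1
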